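**Retrosynthetic overview**
1. Alpinnanin C ⇐ its tris-MOM ether (mild acid) ⇐ Claisen–Schmidt condensation of a ring-A aryl methyl ketone with benzaldehyde; the acetyl group comes from an aryl bromide by Stille coupling.
2. The C5 carbinol (S) ⇐ ketoreductase reduction of the corresponding C5 ketone (enzyme step, catalyst control).
3. The C3 stereocentre (R, set first) ⇐ [Rh(OH)((S)-BINAP)]2-catalysed conjugate addition of an (E)-styrylboronic acid to an (E)-aryl enone.
4. Enone ⇐ HWE of a bromo-bis(MOM)-benzaldehyde (from 5-methoxyresorcinol: MOM, ortho-lithiation/formylation, bromination) with dimethyl (2-oxo-4-phenylbutyl)phosphonate; boronic acid ⇐ 4-hydroxybenzaldehyde (MOM, alkyne, hydroboration).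
5. No ring is formed: the three benzene rings are bought and only acyclic C–C bonds are made.

Assumption: the heptenyl chain is numbered from the styrene carbon (C1) to the CH2Ph carbon (C7), so the target SMILES reads (3R,5S) with both alkenes E; an engineered ketoreductase screening panel is taken as commercially available.

**Route**

Step 1
Reactants: 1 5-methoxyresorcinol (5-methoxybenzene-1,3-diol)
Product: 2 1-methoxy-3,5-bis(methoxymethoxy)benzene
Conditions: NaH (2.4 equiv), DMF, 0 °C; MOMCl (2.4 equiv), 0 °C → rt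
Reagents that add atoms: chloromethyl methyl ether (MOMCl), COCCl
Why: Williamson-type O-alkylation of both phenoxides gives the bis-MOM ether, whose MOM groups later direct lithiation and come off under mild acid.

Step 2
Reactants: 2 1-methoxy-3,5-bis(methoxymethoxy)benzene
Product: 4 4-methoxy-2,6-bis(methoxymethoxy)benzaldehyde, via aryllithium 3 (not isolated)
Conditions: n-BuLi (1.2 equiv), TMEDA, THF, 0 °C, 1 h; DMF (3 equiv), 0 °C → rt; H2O
Reagents that add atoms: N,N-dimethylformamide (DMF), CN(C)C=O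
Why: Directed ortho-metalation occurs at the carbon flanked by the two OMOM groups (cooperative chelation, OMOM a stronger director than OMe), and the aryllithium is formylated by DMF (Bouveault formylation).

Step 3
Reactants: 4 4-methoxy-2,6-bis(methoxymethoxy)benzaldehyde
Product: 5 3-bromo-4-methoxy-2,6-bis(methoxymethoxy)benzaldehyde
Conditions: NBS (1.05 equiv), MeCN, 0 °C → rt, dark
Reagents that add atoms: N-bromosuccinimide (NBS), O=C1CCC(=O)N1Br
Why: Electrophilic aromatic bromination can only occur at the two symmetry-equivalent free positions, which are activated by three alkoxy groups and meta to the aldehyde, and the bromine is the handle for the later acetyl group.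

Step 4
Reactants: 5 3-bromo-4-methoxy-2,6-bis(methoxymethoxy)benzaldehyde; 6 dimethyl (2-oxo-4-phenylbutyl)phosphonate
Product: 7 (1E)-1-[3-bromo-4-methoxy-2,6-bis(methoxymethoxy)phenyl]-5-phenylpent-1-en-3-one
Conditions: NaH (1.1 equiv), THF, 0 °C; then 5, 0 °C → rt
Reagents that add atoms: none
Why: Horner–Wadsworth–Emmons olefination with the stabilised β-ketophosphonate anion gives the E-enone regiospecifically, with no aldol regiochemistry issue.

Step 5
Reactants: 8 4-hydroxybenzaldehyde
Product: 9 4-(methoxymethoxy)benzaldehyde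
Conditions: NaH (1.1 equiv), DMF, 0 °C; MOMCl (1.2 equiv), 0 °C → rt
Reagents that add atoms: chloromethyl methyl ether (MOMCl), COCCl
Why: Williamson-type O-alkylation of the phenoxide gives the same protecting group as on ring A, so one final operation frees all phenols.

Step 6
Reactants: 9 4-(methoxymethoxy)benzaldehyde
Product: 10 1-ethynyl-4-(methoxymethoxy)benzene
Conditions: dimethyl (1-diazo-2-oxopropyl)phosphonate (1.3 equiv), K2CO3 (2 equiv), MeOH, rt
Reagents that add atoms: dimethyl (1-diazo-2-oxopropyl)phosphonate (Ohira–Bestmann reagent), CC(=O)C(=[N+]=[N-])P(=O)(OC)OC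
Why: Seyferth–Gilbert homologation in its Ohira–Bestmann form converts the aromatic aldehyde into the terminal alkyne under mild base that leaves the MOM ether untouched.

Step 7
Reactants: 10 1-ethynyl-4-(methoxymethoxy)benzene
Product: 12 [(E)-2-[4-(methoxymethoxy)phenyl]ethenyl]boronic acid, via catechol alkenylboronate 11 (not isolated)
Conditions: catecholborane (1.2 equiv), Cy2BH (10 mol%), THF, rt; then H2O, rt; crystallisation
Reagents that add atoms: catecholborane, B1Oc2ccccc2O1; water, O
Why: syn, anti-Markovnikov hydroboration of the terminal alkyne fixes the E geometry, and hydrolysis of the catechol ester gives the crystalline alkenylboronic acid.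

Step 8
Reactants: 7 (1E)-1-[3-bromo-4-methoxy-2,6-bis(methoxymethoxy)phenyl]-5-phenylpent-1-en-3-one; 12 [(E)-2-[4-(methoxymethoxy)phenyl]ethenyl]boronic acid (3 equiv)
Product: 13 (5R,6E)-5-[3-bromo-4-methoxy-2,6-bis(methoxymethoxy)phenyl]-7-[4-(methoxymethoxy)phenyl]-1-phenylhept-6-en-3-one
Conditions: [Rh(OH)((S)-BINAP)]2 (2.5 mol%), 1,4-dioxane/H2O 10:1, 50 °C, 16 h
Reagents that add atoms: none
Why: Hayashi–Miyaura asymmetric conjugate addition, in which the alkenyl group passes from boron to the [Rh(OH)((S)-BINAP)]2-derived catalyst and inserts into the E-enone on its α-si face (the face left open by the ligand phenyl groups), setting C5 as R under catalyst control as the first stereocentre; the ligand antipode follows the accepted model and should be confirmed on the first run.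

Step 9
Reactants: 13 (5R,6E)-5-[3-bromo-4-methoxy-2,6-bis(methoxymethoxy)phenyl]-7-[4-(methoxymethoxy)phenyl]-1-phenylhept-6-en-3-one
Product: 14 (3S,5R,6E)-5-[3-bromo-4-methoxy-2,6-bis(methoxymethoxy)phenyl]-7-[4-(methoxymethoxy)phenyl]-1-phenylhept-6-en-3-ol
Conditions: ketoreductase (Prelog-selective, NADPH-dependent, best hit of an engineered panel), NADP+ (cat.), i-PrOH (15% v/v), DMSO (10% v/v), KH2PO4/K2HPO4 buffer (100 mM, pH 7.0), MgSO4 (2 mM), 30 °C
Reagents that add atoms: none
Why: Enzymatic carbonyl reduction in which the ketoreductase places the branched arm in its large pocket and delivers the NADPH hydride to the re face (Prelog selectivity), giving the 3S alcohol under catalyst control regardless of the existing C5 centre, with isopropanol recycling the cofactor.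

Step 10
Reactants: 14 (3S,5R,6E)-5-[3-bromo-4-methoxy-2,6-bis(methoxymethoxy)phenyl]-7-[4-(methoxymethoxy)phenyl]-1-phenylhept-6-en-3-ol
Product: 16 1-{3-[(1E,3R,5S)-5-hydroxy-1-[4-(methoxymethoxy)phenyl]-7-phenylhept-1-en-3-yl]-6-methoxy-2,4-bis(methoxymethoxy)phenyl}ethan-1-one, via aryl enol ether 15 (not isolated)
Conditions: tributyl(1-ethoxyvinyl)stannane (1.5 equiv), Pd(P(t-Bu)3)2 (5 mol%), CsF (2.2 equiv), 1,4-dioxane, 90 °C; then 1 M aq. HCl, THF, 0 °C, 20 min
Reagents that add atoms: tributyl(1-ethoxyvinyl)stannane, CCCC[Sn](CCCC)(CCCC)C(=C)OCC; water, O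
Why: Fluoride-promoted Stille coupling of the hindered, electron-rich aryl bromide with an acetyl-anion equivalent, followed by hydrolysis of the aryl enol ether in acid too dilute and brief to cleave MOM ethers, installs the acetyl group without touching either stereocentre.

Step 11
Reactants: 16 1-{3-[(1E,3R,5S)-5-hydroxy-1-[4-(methoxymethoxy)phenyl]-7-phenylhept-1-en-3-yl]-6-methoxy-2,4-bis(methoxymethoxy)phenyl}ethan-1-one; 17 benzaldehyde (2 equiv)
Product: 18 (2E)-1-{3-[(1E,3R,5S)-5-hydroxy-1-[4-(methoxymethoxy)phenyl]-7-phenylhept-1-en-3-yl]-6-methoxy-2,4-bis(methoxymethoxy)phenyl}-3-phenylprop-2-en-1-one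
Conditions: KOH (10 equiv), EtOH, rt, 24–48 h
Reagents that add atoms: none
Why: Claisen–Schmidt (crossed aldol) condensation of the methyl ketone enolate with non-enolisable benzaldehyde and E1cB dehydration gives the E-chalcone with loss of one molecule of water, while MOM ethers, the free secondary alcohol and the non-acidic C3–H are inert to ethanolic KOH at rt.

Step 12
Reactants: 18 (2E)-1-{3-[(1E,3R,5S)-5-hydroxy-1-[4-(methoxymethoxy)phenyl]-7-phenylhept-1-en-3-yl]-6-methoxy-2,4-bis(methoxymethoxy)phenyl}-3-phenylprop-2-en-1-one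
Product: 19 Alpinnanin C, (2E)-1-{2,4-dihydroxy-3-[(1E,3R,5S)-5-hydroxy-1-(4-hydroxyphenyl)-7-phenylhept-1-en-3-yl]-6-methoxyphenyl}-3-phenylprop-2-en-1-one
Conditions: 2 M HCl in MeOH/THF (3:1), rt → 35 °C, monitored by TLC; NaHCO3 quench as soon as 18 is consumed
Reagents that add atoms: none
Why: Acid-catalysed acetal cleavage (transacetalisation to dimethoxymethane) frees the three phenols, and moderate acid near room temperature with an early quench spares the styrene, the chalcone and both stereocentres, since no bond to C3 or C5 is broken.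

**Compound list**
1 | 5-methoxyresorcinol | COc1cc(O)cc(O)c1 | starting material
2 | 1-methoxy-3,5-bis(methoxymethoxy)benzene | COCOc1cc(OC)cc(OCOC)c1 | intermediate
3 | [4-methoxy-2,6-bis(methoxymethoxy)phenyl]lithium | [Li]c1c(OCOC)cc(OC)cc1OCOC | intermediate
4 | 4-methoxy-2,6-bis(methoxymethoxy)benzaldehyde | COCOc1cc(OC)cc(OCOC)c1C=O | intermediate
5 | 3-bromo-4-methoxy-2,6-bis(methoxymethoxy)benzaldehyde | COCOc1cc(OC)c(Br)c(OCOC)c1C=O | intermediate
6 | dimethyl (2-oxo-4-phenylbutyl)phosphonate | COP(=O)(OC)CC(=O)CCc1ccccc1 | starting material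
7 | (1E)-1-[3-bromo-4-methoxy-2,6-bis(methoxymethoxy)phenyl]-5-phenylpent-1-en-3-one | COCOc1cc(OC)c(Br)c(OCOC)c1/C=C/C(=O)CCc1ccccc1 | intermediate
8 | 4-hydroxybenzaldehyde | O=Cc1ccc(O)cc1 | starting material
9 | 4-(methoxymethoxy)benzaldehyde | COCOc1ccc(C=O)cc1 | intermediate
10 | 1-ethynyl-4-(methoxymethoxy)benzene | COCOc1ccc(C#C)cc1 | intermediate
11 | 2-[(E)-2-[4-(methoxymethoxy)phenyl]ethenyl]-1,3,2-benzodioxaborole | COCOc1ccc(/C=C/B2Oc3ccccc3O2)cc1 | intermediate
12 | [(E)-2-[4-(methoxymethoxy)phenyl]ethenyl]boronic acid | COCOc1ccc(/C=C/B(O)O)cc1 | intermediate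
13 | (5R,6E)-5-[3-bromo-4-methoxy-2,6-bis(methoxymethoxy)phenyl]-7-[4-(methoxymethoxy)phenyl]-1-phenylhept-6-en-3-one | COCOc1cc(OC)c(Br)c(OCOC)c1[C@@H](/C=C/c1ccc(OCOC)cc1)CC(=O)CCc1ccccc1 | intermediate
14 | (3S,5R,6E)-5-[3-bromo-4-methoxy-2,6-bis(methoxymethoxy)phenyl]-7-[4-(methoxymethoxy)phenyl]-1-phenylhept-6-en-3-ol | COCOc1cc(OC)c(Br)c(OCOC)c1[C@@H](/C=C/c1ccc(OCOC)cc1)C[C@@H](O)CCc1ccccc1 | intermediate
15 | (3S,5R,6E)-5-[3-(1-ethoxyethenyl)-4-methoxy-2,6-bis(methoxymethoxy)phenyl]-7-[4-(methoxymethoxy)phenyl]-1-phenylhept-6-en-3-ol | COCOc1cc(OC)c(C(=C)OCC)c(OCOC)c1[C@@H](/C=C/c1ccc(OCOC)cc1)C[C@@H](O)CCc1ccccc1 | intermediate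
16 | 1-{3-[(1E,3R,5S)-5-hydroxy-1-[4-(methoxymethoxy)phenyl]-7-phenylhept-1-en-3-yl]-6-methoxy-2,4-bis(methoxymethoxy)phenyl}ethan-1-one | COCOc1cc(OC)c(C(C)=O)c(OCOC)c1[C@@H](/C=C/c1ccc(OCOC)cc1)C[C@@H](O)CCc1ccccc1 | intermediate
17 | benzaldehyde | O=Cc1ccccc1 | starting material
18 | (2E)-1-{3-[(1E,3R,5S)-5-hydroxy-1-[4-(methoxymethoxy)phenyl]-7-phenylhept-1-en-3-yl]-6-methoxy-2,4-bis(methoxymethoxy)phenyl}-3-phenylprop-2-en-1-one | COCOc1cc(OC)c(C(=O)/C=C/c2ccccc2)c(OCOC)c1[C@@H](/C=C/c1ccc(OCOC)cc1)C[C@@H](O)CCc1ccccc1 | intermediate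
19 | Alpinnanin C | COc1cc(O)c([C@@H](/C=C/c2ccc(O)cc2)C[C@@H](O)CCc2ccccc2)c(O)c1C(=O)/C=C/c1ccccc1 | target

**Totals**
Total step count: 12. Longest linear sequence: 9 steps (steps 1, 2, 3, 4, 8, 9, 10, 11, 12, from 1 to 19); the boronic acid branch (steps 5–7) joins at step 8.

**Three steps most likely to fail**

Step 8. The enone carries an electron-rich aryl group with two ortho substituents, so insertion may be slow, 12 may protodeboronate and the ee may suffer. The fallback sets out from 7 and 12 and comes back at 13. It replaces the rhodium cycle by an organocatalytic conjugate alkenylboration of the Chong type: 7 and 12 are heated in toluene with 4 Å sieves, 20 mol% of 3,3'-bis(pentafluorophenyl)-BINOL (the antipode that gives the 5R ketone) and Mg(Ot-Bu)2 (10 mol%). The BINOL boronate binds the ketone oxygen, which is made more basic by the electron-rich aryl group, and delivers the alkenyl group through a closed six-membered transition state, so no metal–alkene complex is needed. This way makes no new compound (F0).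

Step 9. The ketone has two large arms and may be a poor substrate for every enzyme in the panel, or may be reduced with low selectivity. The fallback sets out from 13 and comes back at 14. NaBH4 in MeOH at 0 °C gives 14 together with its carbinol epimer, (3R,5R,6E)-5-[3-bromo-4-methoxy-2,6-bis(methoxymethoxy)phenyl]-7-[4-(methoxymethoxy)phenyl]-1-phenylhept-6-en-3-ol F1, and the two are separated by chromatography. The epimer is then inverted by a Mitsunobu reaction (4-nitrobenzoic acid, PPh3, DIAD, THF, 0 °C → rt) to (3S,5R,6E)-5-[3-bromo-4-methoxy-2,6-bis(methoxymethoxy)phenyl]-7-[4-(methoxymethoxy)phenyl]-1-phenylhept-6-en-3-yl 4-nitrobenzoate F2. Methanolysis (K2CO3, MeOH, rt) returns 14, so all material converges on the 3S alcohol.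

Step 12. Protic acid can protonate the 4-hydroxystyrene, leading to attack by the C5 hydroxyl or an ortho phenol (tetrahydropyran or flavan formation), or can close the chalcone to a flavanone. The fallback sets out from 18 and comes back at 19. TESOTf (8 equiv) and 2,2'-bipyridyl (12 equiv) in CH2Cl2 at 0 °C → rt exchange the three aryl MOM ethers directly for aryl triethylsilyl ethers and silylate the C5 hydroxyl. This gives (2E)-1-{6-methoxy-3-[(1E,3R,5S)-7-phenyl-5-(triethylsilyloxy)-1-[4-(triethylsilyloxy)phenyl]hept-1-en-3-yl]-2,4-bis(triethylsilyloxy)phenyl}-3-phenylprop-2-en-1-one F3. HF·pyridine buffered with pyridine in THF at 0 °C then removes all four silyl groups and gives 19 without mineral acid.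

**Further compounds**
F0 | step 8 | none | none
F1 | step 9 | (3R,5R,6E)-5-[3-bromo-4-methoxy-2,6-bis(methoxymethoxy)phenyl]-7-[4-(methoxymethoxy)phenyl]-1-phenylhept-6-en-3-ol | COCOc1cc(OC)c(Br)c(OCOC)c1[C@@H](/C=C/c1ccc(OCOC)cc1)C[C@H](O)CCc1ccccc1
F2 | step 9 | (3S,5R,6E)-5-[3-bromo-4-methoxy-2,6-bis(methoxymethoxy)phenyl]-7-[4-(methoxymethoxy)phenyl]-1-phenylhept-6-en-3-yl 4-nitrobenzoate | COCOc1cc(OC)c(Br)c(OCOC)c1[C@@H](/C=C/c1ccc(OCOC)cc1)C[C@@H](OC(=O)c1ccc(cc1)[N+](=O)[O-])CCc1ccccc1
F3 | step 12 | (2E)-1-{6-methoxy-3-[(1E,3R,5S)-7-phenyl-5-(triethylsilyloxy)-1-[4-(triethylsilyloxy)phenyl]hept-1-en-3-yl]-2,4-bis(triethylsilyloxy)phenyl}-3-phenylprop-2-en-1-one | CC[Si](CC)(CC)Oc1cc(OC)c(C(=O)/C=C/c2ccccc2)c(O[Si](CC)(CC)CC)c1[C@@H](/C=C/c1ccc(O[Si](CC)(CC)CC)cc1)C[C@@H](O[Si](CC)(CC)CC)CCc1ccccc1
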